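## Analysis of the target

Compound 14 is a C2-symmetric 3,3''-biflavanone: two chroman-4-one units (ring A fused to the pyranone ring C), each with a 4-methoxyphenyl ring B at C2, joined through the C3–C3'' bond. The four stereocentres C2, C3, C3'' and C2'' are contiguous and configured 2S,3R,2''S,3''R. H-2 and H-3 are trans in each pyranone and the two halves are homochiral, so 14 is the chiral and not the meso diastereomer about the central bond. Each ring A carries a methoxy group at C5, next to the carbonyl, and a free hydroxyl at C7, which is the reverse of what alkylation of a 5,7-dihydroxyflavanone delivers, because the 5-OH is chelated to C4=O. The C3–H bonds are alpha to a ketone and beta to O1, so base can enolise C3 or open ring C by expelling the phenoxide, and the 4-methoxyphenyl group makes the C2–O1 bond ionisable under acid. The difficulty lies in the congested C3–C3'' bond between two stereogenic alpha-carbons, in the control of four adjacent stereocentres, and in bringing in ring A with its unsymmetrical oxygen pattern. The route rests on the chain C2–C3–C3''–C2'': each end carbon bears an aryl group and an oxygen, and each inner carbon bears a carbon at the carboxyl oxidation level (C4, C4''). This is the pattern of the 8–8' dehydrodimer of a 4-hydroxycinnamic acid (C7 = C2, C8 = C3, C9 = C4) in its dilactone form, in which the C4 carboxyl is esterified by the oxygen on C2'' and the C4'' carboxyl by the oxygen on C2.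

## Retrosynthetic reasoning

14 from 13. The two O–Si bonds at O7 and O7'' are cut last. The 7-hydroxyls travel as triisopropylsilyl ethers because this group is inert to organolithium, hydrogenolysis and Mitsunobu conditions. It is also the element that later decides where ring A is metalated. The forward step has to remove it without exposing the flavanone to base.

13 from 12. The bonds O1–C2 and O1''–C2'' are cut. In the cinnamate dimer the oxygen on each of these carbons is a carboxylate oxygen, not the ring A oxygen, so it has to be exchanged in any case. Closing the ether by SN2 at carbon turns the R carbinol centres of 12 into the S centres of 13 and places each aryl group trans to the C3 substituent. Cutting O1–C8a instead (ring closure by substitution at the arene) would keep the carbinol configuration and give the 2,3-cis series. The forward reaction has to displace at a 4-methoxybenzylic carbon faster than that carbon ionises or the beta-hydroxy ketone eliminates.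

12 from 11. Only the two benzyl groups on the oxygens ortho to the ketones are removed. A neutral, non-acidic unmasking is wanted because 11 holds beta-hydroxy ketones that dehydrate under acid and undergo retro-aldol cleavage under base.

11 from 5 and 8. The aryl–acyl bonds C4–C4a and C4''–C4a'' are cut. Each lactone carbonyl of 5 serves as the acyl donor and ring A arrives as the aryllithium 9, made from 8, through the tetrahedral adduct 10. Acyl–oxygen cleavage releases the C2 and C2'' hydroxyls without touching a stereocentre. Ring A enters with its final pattern (methoxy at the future C5, protected oxygens at the future O1 and O7), so no late differentiation of ring A oxygens is needed. In 8 only the position between the benzyloxy and methoxy groups is free of a neighbouring silyl ether, which is what makes the metalation regioselective.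

8 from 7 from 6. Two O-protections of the symmetric diol 6, benzylation first and silylation second, give 8. The first is statistical and is accepted because both partners are cheap.

5 from 4 from 3. The single enantiomer 5 is taken from racemic 4 by resolution, since the dimerisation offers no absolute control. The phenols of 3 are methylated before the resolution because the free para-hydroxybenzylic lactone is labile towards base, whereas its dimethyl ether is not.

3 from 2 from 1. This is the key disconnection: the C3–C3'' bond and the two lactone C–O bonds are cut, which leads through the bis(quinone methide) 2 to two molecules of 1. It is made here because it takes apart the most hindered bond of the target and two rings at once, gives a commercial acid, and fixes the relative configuration of all four stereocentres in a rigid cis-fused bicycle. The forward reaction has to favour 8–8' coupling over the other radical coupling modes.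

## Alternatives that were turned down

Alternative 1: Both rings A are disconnected at C4a–C5 (and the corresponding bond of the other half), which leads back to a bis(benzylidene)succinyl core carrying two open-chain 3,5,7-trioxo ester arms. In the forward key step Mg(OCH3)2 chelates each arm, the methylene next to the C4 ketone attacks the terminal ester, and enolisation aromatises both rings to give the bis(2,4,6-trihydroxyphenyl) diketone A1. In its favour, the step copies the polyketide folding of flavonoid biosynthesis, needs no organometallic reagent and raises no regiochemical question in ring A. Against it for this target, A1 still has C2=C3 and C2''=C3'' double bonds, so all four stereocentres remain to be made by two oxa-Michael closures and two protonations. Neither the C3/C3'' relationship (chiral versus meso) nor the absolute configuration is controlled. Ring A emerges as a symmetrical phloroglucinol, so the 5-methoxy-7-hydroxy pattern requires methylation of the chelated, least reactive hydroxyl while the 7-OH stays free. The poly-beta-carbonyl precursor is long to assemble and can also fold by aldol pathways. Alternative 1 is stronger in that it avoids a radical coupling of modest selectivity and a resolution. The chosen strategy offers the complete C2–C3–C3''–C2'' stereotetrad from one step and a ring A that arrives already differentiated.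

Alternative 2: Each pyranone is disconnected at O1–C8a and C4–C4a, so that both rings A come from arynes and the core is an open-chain bis(beta-hydroxy ester). In the forward key step CsF releases two 3,5-dibenzyloxyarynes, each takes up a C2 alkoxide at the carbon distal to the neighbouring benzyloxy group, and each aryl anion then attacks the adjacent methyl ester, giving the tetrabenzyl ether A2. In its favour, no bond to a stereocentre is made or broken, the regiochemistry of alkoxide addition to 3-alkoxyarynes is predictable, and the step is highly convergent. Against it, A2 carries benzyl ethers at both O5 and O7, so after debenzylation the chelated 5-OH must be methylated while the more reactive 7-OH is kept free, under basic conditions that open 3-substituted flavanones. The beta-alkoxide ester is exposed to retro-aldol cleavage and to elimination under the fluoride conditions. Protonation of the aryl anion competes with acyl transfer at each of four bond-forming events. The substrate needs the carbinol configuration of the target itself (retention), which is the epimer at both carbinol carbons of what ring-opening of 5 would provide, so its stereocontrolled synthesis is a separate unsolved problem. Alternative 2 is stronger in leaving the stereocentres untouched during ring formation. The chosen strategy offers a one-step access to the carbon skeleton and the correct ring A pattern from the start, and it pays for this with an inverting closure at an ionisable centre.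

Alternative 3: Each pyranone is disconnected at C3–C4 (and C3''–C4''), and the C3–C3'' unit is traced back to the alkyne of a 1,4-diarylbut-2-yne-1,4-diol whose two oxygens carry 2-formylaryl groups. In the forward key step a triazolium-derived carbene with mild base converts each aldehyde into an acyl anion equivalent. The first adds across the alkyne (hydroacylation, C3–C4) and the second adds in Stetter fashion to C3'' of the resulting enone (C3''–C4''), giving the dibenzyl ether A3, one hydrogenolysis away from 14. In its favour, the endgame is the shortest of all, A3 already has the 5-methoxy-7-benzyloxy pattern, and the C2 and C2'' centres can come from an enantioenriched ynediol, so no resolution is needed. On step count after the key step and on absolute stereocontrol it is stronger than the chosen strategy. Against it, carbene-catalysed hydroacylation of unactivated internal alkynes is narrow in scope, and the aldehydes are flanked by two oxygen substituents, which makes them hindered and electron-rich. C3 and C3'' are both created in the step, and their relative and trans configuration is left to substrate control in a protonation. The doubly activated (propargylic and 4-methoxybenzylic) aryl ethers of the substrate are prone to ionisation. The chosen strategy offers a key step with close precedent that fixes the C3–C3'' bond and its configuration unambiguously, at the price of working from a racemate.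

Key step: step 1

Remarks on the chemistry (assumptions):
- Flavanone locants are used throughout (O1, C2, C3, C4, C4a–C8a for one half, doubly primed for the other).
- Compounds 2, 3 and 4 are racemic, and their SMILES show the enantiomer that is carried on.
- Compound 11 is written as the open hydroxy ketone; equilibration with its five-membered hemiketal would not change the plan.
- The absolute configuration of 5 is to be confirmed (X-ray anomalous dispersion or electronic circular dichroism) before it is used.

## Route

Step 1
Reactants: 1 p-coumaric acid (two molecules)
Product: 3 rac-(3R,3aR,6R,6aR)-3,6-bis(4-hydroxyphenyl)tetrahydro-1H,3H-furo[3,4-c]furan-1,4-dione (exo,exo), via bis(quinone methide) diacid 2 (not isolated)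
Conditions: FeCl3·6H2O (2.2 equiv, slow addition), acetone–H2O, rt
Reagents that add atoms: none
Why: Trivalent iron oxidises the phenol by one electron, and two phenoxyl radicals, which carry high spin density at the side-chain carbon next to the carboxyl group, combine there to form the C3–C3'' bond and the bis(quinone methide) 2. The closest known reaction type is the FeCl3- or oxidase-mediated 8–8' dehydrodimerisation of ferulic and sinapic acid to furofuranone dilactones. Each carboxyl group then adds to the methide carbon of the other half, so both rings close as 5-exo-trig conjugate additions of oxygen to a para-quinone methide, each driven by rearomatisation. The two ring-fusion centres (C3a and C6a, the future C3 and C3'') arise in the radical combination without control, but only the C2-symmetric diastereomer of 2 can lactonise twice to the cis-fused bicycle, while the meso form stops after one closure and is lost. The two benzylic centres (C3 and C6, the future C2 and C2'') are set in the lactonisations, where the aryl groups take the convex face of the bicycle because the concave face is crowded and because the para-hydroxybenzylic C–O bonds can re-ionise, which makes the exo arrangement also the thermodynamic one. The step needs 8–8' coupling to win over 8–5 and 8–O–4 coupling, and 1, with two free ortho positions, offers no bias beyond the spin density at C8 and the irreversible double lactonisation that removes the 8–8' adduct, so only a modest share of 3 is to be expected. There is no absolute control and 3 should form as the racemate.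

Step 2
Reactants: 3 rac-dilactone bisphenol
Product: 4 rac-(3R,3aR,6R,6aR)-3,6-bis(4-methoxyphenyl)tetrahydro-1H,3H-furo[3,4-c]furan-1,4-dione
Conditions: CH2N2 (excess), Et2O–MeOH–THF, 0 °C → rt
Reagents that add atoms: diazomethane, C=[N+]=[N-]
Why: O-Methylation of phenols with diazomethane needs no base, which matters because the phenoxide of 3 can expel the para-benzylic carboxylate and reopen the lactone through the quinone methide; no stereocentre is touched.

Step 3
Reactants: 4 rac-dilactone dimethyl ether
Product: 5 (3R,3aR,6R,6aR)-3,6-bis(4-methoxyphenyl)tetrahydro-1H,3H-furo[3,4-c]furan-1,4-dione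
Conditions: preparative HPLC, cellulose tris(3,5-dimethylphenylcarbamate) on silica, n-hexane–i-PrOH, rt
Reagents that add atoms: none
Why: Resolution of a racemate by chromatography on a chiral stationary phase; a rigid diaryl dilactone with several hydrogen-bond acceptors is the kind of analyte that polysaccharide carbamate phases separate, and the wanted enantiomer is identified as stated in the remarks while the other is set aside.

Step 4
Reactants: 6 5-methoxyresorcinol
Product: 7 3-(benzyloxy)-5-methoxyphenol
Conditions: BnBr (1.0 equiv), K2CO3 (1.1 equiv), acetone, reflux
Reagents that add atoms: benzyl bromide, BrCc1ccccc1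
Why: Williamson ether synthesis; 6 is symmetric, so mono-alkylation is statistical, and over-alkylated material and unchanged 6 are removed by chromatography and recycled.

Step 5
Reactants: 7 3-(benzyloxy)-5-methoxyphenol
Product: 8 [3-(benzyloxy)-5-methoxyphenoxy]tri(propan-2-yl)silane
Conditions: i-Pr3SiCl (1.2 equiv), imidazole (2.5 equiv), DMF, rt
Reagents that add atoms: chlorotri(propan-2-yl)silane, CC(C)[Si](Cl)(C(C)C)C(C)C
Why: Standard silylation of a phenol; the bulky, non-coordinating silyl ether protects the future 7-OH and shields both ring positions next to it.

Step 6
Reactants: 8 [3-(benzyloxy)-5-methoxyphenoxy]tri(propan-2-yl)silane (2.6 equiv) and 5 (3R,3aR,6R,6aR)-dilactone dimethyl ether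
Product: 11 (2R,3R)-1,4-bis[2-(benzyloxy)-6-methoxy-4-{[tri(propan-2-yl)silyl]oxy}phenyl]-2,3-bis[(R)-hydroxy(4-methoxyphenyl)methyl]butane-1,4-dione, via aryllithium 9 (not isolated), via dilithium bis(hemiketalate) 10 (not isolated)
Conditions: 8, n-BuLi (2.5 equiv), THF, 0 °C; then 5, THF, −78 → −40 °C; aq NH4Cl, −40 °C
Reagents that add atoms: none
Why: Directed ortho-lithiation: the only ring position of 8 not flanked by the silyl ether lies between the benzyloxy and methoxy groups, which cooperate to direct n-BuLi there. Aryllithium 9 adds once to each lactone carbonyl from the convex face (nucleophilic acyl addition), and the di-ortho-substituted aryl group makes adduct 10 too hindered for a second addition, as in the addition of 2,4,6-trialkoxyphenyllithiums to aldonolactones. Only acyl–oxygen bonds break, so all four stereocentres keep their configuration.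

Step 7
Reactants: 11 bis(benzyloxyaryl) bis(hydroxy ketone)
Product: 12 (2R,3R)-1,4-bis[2-hydroxy-6-methoxy-4-{[tri(propan-2-yl)silyl]oxy}phenyl]-2,3-bis[(R)-hydroxy(4-methoxyphenyl)methyl]butane-1,4-dione
Conditions: H2 (1 atm), 10% Pd/C, EtOAc, rt, stopped after uptake of 2 equiv
Reagents that add atoms: none
Why: Hydrogenolysis of the two aryl benzyl ethers, which in neutral ethyl acetate should cleave much faster than the secondary 4-methoxybenzylic alcohols are reduced, while the hindered aryl ketones and the silyl ethers are inert. The freed phenols hydrogen-bond to the ketones, which favours the open hydroxy ketone over the hemiketal.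

Step 8
Reactants: 12 bis(2-hydroxyaryl) bis(hydroxy ketone)
Product: 13 7,7''-bis-O-[tri(propan-2-yl)silyl]-4',4''',5,5''-tetramethylchamaejasmin (2S,3R,2''S,3''R)
Conditions: PPh3 (3 equiv), DIAD (3 equiv), THF (0.01 M), 0 °C → rt
Reagents that add atoms: none
Why: Twofold intramolecular Mitsunobu etherification: each carbinol is activated as its alkoxyphosphonium ion and displaced by the neighbouring phenoxide in a 6-exo-tet SN2 closure, the same closure by which 3-aryl-3-hydroxy-1-(2-hydroxyphenyl)propan-1-ones are turned into flavanones. Inversion converts both R carbinol carbons into the S centres C2 and C2'' and places each aryl group trans to the C3 substituent, while C3 and C3'' are not involved. High dilution suppresses intermolecular etherification.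

Step 9
Reactants: 13 bis(silyl ether)
Product: 14 4',4''',5,5''-tetramethylchamaejasmin
Conditions: Bu4NF (2.2 equiv), AcOH (2.5 equiv), THF, 0 °C
Reagents that add atoms: none
Why: Fluoride-mediated cleavage of the two aryl silyl ethers; acetic acid buffers the medium so that the 3-substituted flavanone is neither enolised at C3 nor ring-opened.

## Compound list

1 | p-coumaric acid, (E)-3-(4-hydroxyphenyl)prop-2-enoic acid | O=C(O)/C=C/c1ccc(O)cc1 | starting material
2 | (2S,3S)-2,3-bis[(4-oxocyclohexa-2,5-dien-1-ylidene)methyl]butanedioic acid, racemic C2-symmetric diastereomer, not isolated | O=C1C=CC(=C[C@H](C(=O)O)[C@@H](C(=O)O)C=C2C=CC(=O)C=C2)C=C1 | intermediate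
3 | rac-(3R,3aR,6R,6aR)-3,6-bis(4-hydroxyphenyl)tetrahydro-1H,3H-furo[3,4-c]furan-1,4-dione (exo,exo) | Oc1ccc([C@@H]2OC(=O)[C@@H]3[C@H]2C(=O)O[C@H]3c2ccc(O)cc2)cc1 | intermediate
4 | rac-(3R,3aR,6R,6aR)-3,6-bis(4-methoxyphenyl)tetrahydro-1H,3H-furo[3,4-c]furan-1,4-dione | COc1ccc([C@@H]2OC(=O)[C@@H]3[C@H]2C(=O)O[C@H]3c2ccc(OC)cc2)cc1 | intermediate
5 | (3R,3aR,6R,6aR)-3,6-bis(4-methoxyphenyl)tetrahydro-1H,3H-furo[3,4-c]furan-1,4-dione, single enantiomer | COc1ccc([C@@H]2OC(=O)[C@@H]3[C@H]2C(=O)O[C@H]3c2ccc(OC)cc2)cc1 | intermediate
6 | 5-methoxyresorcinol, 5-methoxybenzene-1,3-diol | COc1cc(O)cc(O)c1 | starting material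
7 | 3-(benzyloxy)-5-methoxyphenol | COc1cc(O)cc(OCc2ccccc2)c1 | intermediate
8 | [3-(benzyloxy)-5-methoxyphenoxy]tri(propan-2-yl)silane | COc1cc(OCc2ccccc2)cc(O[Si](C(C)C)(C(C)C)C(C)C)c1 | intermediate
9 | [2-(benzyloxy)-6-methoxy-4-{[tri(propan-2-yl)silyl]oxy}phenyl]lithium, not isolated | [Li]c1c(OC)cc(O[Si](C(C)C)(C(C)C)C(C)C)cc1OCc1ccccc1 | intermediate
10 | dilithium (3R,3aR,6R,6aR)-1,4-bis[2-(benzyloxy)-6-methoxy-4-{[tri(propan-2-yl)silyl]oxy}phenyl]-3,6-bis(4-methoxyphenyl)tetrahydro-1H,3H-furo[3,4-c]furan-1,4-diolate, configuration at C1 and C4 not defined, not isolated | COc1ccc([C@@H]2OC([O-])(c3c(OC)cc(O[Si](C(C)C)(C(C)C)C(C)C)cc3OCc3ccccc3)[C@@H]3[C@H]2C([O-])(c2c(OC)cc(O[Si](C(C)C)(C(C)C)C(C)C)cc2OCc2ccccc2)O[C@H]3c2ccc(OC)cc2)cc1.[Li+].[Li+] | intermediate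
11 | (2R,3R)-1,4-bis[2-(benzyloxy)-6-methoxy-4-{[tri(propan-2-yl)silyl]oxy}phenyl]-2,3-bis[(R)-hydroxy(4-methoxyphenyl)methyl]butane-1,4-dione | COc1ccc([C@H](O)[C@H](C(=O)c2c(OC)cc(O[Si](C(C)C)(C(C)C)C(C)C)cc2OCc2ccccc2)[C@@H](C(=O)c2c(OC)cc(O[Si](C(C)C)(C(C)C)C(C)C)cc2OCc2ccccc2)[C@@H](O)c2ccc(OC)cc2)cc1 | intermediate
12 | (2R,3R)-1,4-bis[2-hydroxy-6-methoxy-4-{[tri(propan-2-yl)silyl]oxy}phenyl]-2,3-bis[(R)-hydroxy(4-methoxyphenyl)methyl]butane-1,4-dione | COc1ccc([C@H](O)[C@H](C(=O)c2c(OC)cc(O[Si](C(C)C)(C(C)C)C(C)C)cc2O)[C@@H](C(=O)c2c(OC)cc(O[Si](C(C)C)(C(C)C)C(C)C)cc2O)[C@@H](O)c2ccc(OC)cc2)cc1 | intermediate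
13 | 7,7''-bis-O-[tri(propan-2-yl)silyl]-4',4''',5,5''-tetramethylchamaejasmin (2S,3R,2''S,3''R) | COc1ccc([C@H]2Oc3cc(O[Si](C(C)C)(C(C)C)C(C)C)cc(OC)c3C(=O)[C@@H]2[C@H]2C(=O)c3c(OC)cc(O[Si](C(C)C)(C(C)C)C(C)C)cc3O[C@@H]2c2ccc(OC)cc2)cc1 | intermediate
14 | 4',4''',5,5''-tetramethylchamaejasmin (2S,3R,2''S,3''R) | COc1ccc([C@H]2Oc3cc(O)cc(OC)c3C(=O)[C@@H]2[C@H]2C(=O)c3c(OC)cc(O)cc3O[C@@H]2c2ccc(OC)cc2)cc1 | target

## Step count and least certain steps

Total: 9 steps. The longest linear sequence is 7 steps (steps 1, 2, 3, 6, 7, 8 and 9 from 1). The ring A branch (steps 4 and 5 from 6) joins at step 6.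

Step 1 (key step). The most likely failure is radical coupling through a ring carbon or the phenol oxygen (8–5 and 8–O–4 modes), followed by further oxidation and oligomerisation, because the unsubstituted ortho positions of 1 leave these modes open. Loss of the meso 8–8' adduct also costs material. Fallback: the dilactone is built without radicals. This fallback does not set out from 1 to 3 but from commercial 4-methoxybenzaldehyde and N,N,N',N'-tetramethylsuccinamide. Double aldol addition of the dilithium dienolate of the diamide (LiN(i-Pr)2, THF, −78 °C) to the aldehyde should give racemic (2R,3R)-2,3-bis[(R)-hydroxy(4-methoxyphenyl)methyl]-N,N,N',N'-tetramethylbutanediamide F1 together with carbinol epimers. Acid-mediated lactonisation (p-TsOH·H2O, toluene, 80 °C) should then converge on the exo,exo dilactone, since the 4-methoxybenzylic C–O bonds ionise reversibly. The fallback comes back to the route at 4, before the resolution, and step 2 falls away.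

Step 6. Proton transfer may compete with addition: the basic aryllithium can remove the ring-fusion proton alpha to a lactone carbonyl, after which the beta-carboxylate is expelled and the bicycle unravels. During metalation, deprotonation of the benzylic CH2 of the benzyl ether and [1,2]-Wittig rearrangement may compete with ring lithiation. Fallback, setting out from 5: aminolysis with Me(MeO)NH·HCl and AlMe3 (CH2Cl2, 0 °C) should give (2R,3R)-2,3-bis[(R)-hydroxy(4-methoxyphenyl)methyl]-N1,N4-dimethoxy-N1,N4-dimethylbutanediamide F2. This is silylated at once (Et3SiCl, imidazole, DMF) to the bis(triethylsilyl) ether F3, so that it cannot relactonise. Addition of 9 (THF, −78 → 0 °C) to the two N-methoxy-N-methylamide groups stops at the ketone stage through the chelated adduct and should give the bis(triethylsilyl) ether F4 of 11. Cleavage of the alkyl silyl ethers with AcOH–THF–H2O at rt, which leaves the aryl silyl ethers in place, comes back to the route at 11.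

Step 7. Over-reduction is the concern: hydrogenolysis of the 4-methoxybenzylic C–OH bonds once the benzyl ethers are gone, because the electron-rich aryl group activates these bonds towards palladium. Fallback, setting out from 6 and 5: the benzyl ether is replaced by a methoxymethyl ether that is removed without hydrogen. Mono-alkylation of 6 (MeOCH2Cl, i-Pr2NEt, CH2Cl2) gives 3-methoxy-5-(methoxymethoxy)phenol F5, and silylation (i-Pr3SiCl, imidazole) gives [3-methoxy-5-(methoxymethoxy)phenoxy]tri(propan-2-yl)silane F6. Lithiation with n-BuLi between the acetal and methoxy groups, which has no Wittig pathway, gives the aryllithium F7. Addition to 5 as in step 6 gives the bis(methoxymethyl ether) F8 of 12. Cleavage of the acetals ortho to the ketones on NaHSO4·SiO2 (CH2Cl2, rt), assisted by chelation, comes back to the route at 12.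

Step 8. The alkoxyphosphonium ion at the 4-methoxybenzylic carbon may ionise before the phenoxide attacks, which would erode the inversion. It may also undergo beta-elimination towards the enone, which would erase C3. Participation of the remote ketone oxygen is a further, less likely, diversion. Fallback, setting out from 12 and making no new compound (F0): the closure is run deliberately through the benzylic cation, with catalytic camphorsulfonic acid in CH2Cl2–(CF3)2CHOH at 0 °C, as in the acid-catalysed dehydrative etherification of electron-rich benzylic alcohols by phenols. The configuration at C2 and C2'' is then set by the neighbouring C3 and C3'' centres, which should place the aryl groups pseudo-equatorial and trans, and not by inversion. The fallback comes back to the route at 13.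

## Further compounds

F1 | step 1 | rac-(2R,3R)-2,3-bis[(R)-hydroxy(4-methoxyphenyl)methyl]-N,N,N',N'-tetramethylbutanediamide | COc1ccc([C@H](O)[C@H](C(=O)N(C)C)[C@@H](C(=O)N(C)C)[C@@H](O)c2ccc(OC)cc2)cc1
F2 | step 6 | (2R,3R)-2,3-bis[(R)-hydroxy(4-methoxyphenyl)methyl]-N1,N4-dimethoxy-N1,N4-dimethylbutanediamide | COc1ccc([C@H](O)[C@H](C(=O)N(C)OC)[C@@H](C(=O)N(C)OC)[C@@H](O)c2ccc(OC)cc2)cc1
F3 | step 6 | (2R,3R)-N1,N4-dimethoxy-2,3-bis[(R)-(4-methoxyphenyl)(triethylsilyloxy)methyl]-N1,N4-dimethylbutanediamide | COc1ccc([C@H](O[Si](CC)(CC)CC)[C@H](C(=O)N(C)OC)[C@@H](C(=O)N(C)OC)[C@@H](O[Si](CC)(CC)CC)c2ccc(OC)cc2)cc1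
F4 | step 6 | (2R,3R)-1,4-bis[2-(benzyloxy)-6-methoxy-4-{[tri(propan-2-yl)silyl]oxy}phenyl]-2,3-bis[(R)-(4-methoxyphenyl)(triethylsilyloxy)methyl]butane-1,4-dione | COc1ccc([C@H](O[Si](CC)(CC)CC)[C@H](C(=O)c2c(OC)cc(O[Si](C(C)C)(C(C)C)C(C)C)cc2OCc2ccccc2)[C@@H](C(=O)c2c(OC)cc(O[Si](C(C)C)(C(C)C)C(C)C)cc2OCc2ccccc2)[C@@H](O[Si](CC)(CC)CC)c2ccc(OC)cc2)cc1
F5 | step 7 | 3-methoxy-5-(methoxymethoxy)phenol | COCOc1cc(O)cc(OC)c1
F6 | step 7 | [3-methoxy-5-(methoxymethoxy)phenoxy]tri(propan-2-yl)silane | COCOc1cc(OC)cc(O[Si](C(C)C)(C(C)C)C(C)C)c1
F7 | step 7 | [2-methoxy-6-(methoxymethoxy)-4-{[tri(propan-2-yl)silyl]oxy}phenyl]lithium | [Li]c1c(OC)cc(O[Si](C(C)C)(C(C)C)C(C)C)cc1OCOC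
F8 | step 7 | (2R,3R)-2,3-bis[(R)-hydroxy(4-methoxyphenyl)methyl]-1,4-bis[2-methoxy-6-(methoxymethoxy)-4-{[tri(propan-2-yl)silyl]oxy}phenyl]butane-1,4-dione | COc1ccc([C@H](O)[C@H](C(=O)c2c(OC)cc(O[Si](C(C)C)(C(C)C)C(C)C)cc2OCOC)[C@@H](C(=O)c2c(OC)cc(O[Si](C(C)C)(C(C)C)C(C)C)cc2OCOC)[C@@H](O)c2ccc(OC)cc2)cc1
F0 | step 8 | none | none
A1 | alternative 1 | (2E,3E)-2,3-bis(4-methoxybenzylidene)-1,4-bis(2,4,6-trihydroxyphenyl)butane-1,4-dione | COc1ccc(/C=C(/C(=O)c2c(O)cc(O)cc2O)C(=C/c2ccc(OC)cc2)\C(=O)c2c(O)cc(O)cc2O)cc1
A2 | alternative 2 | 5,5'',7,7''-tetra-O-benzyl-4',4'''-di-O-methylchamaejasmin | COc1ccc([C@H]2Oc3cc(OCc4ccccc4)cc(OCc4ccccc4)c3C(=O)[C@@H]2[C@H]2C(=O)c3c(OCc4ccccc4)cc(OCc4ccccc4)cc3O[C@@H]2c2ccc(OC)cc2)cc1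
A3 | alternative 3 | 7,7''-di-O-benzyl-4',4''',5,5''-tetramethylchamaejasmin | COc1ccc([C@H]2Oc3cc(OCc4ccccc4)cc(OC)c3C(=O)[C@@H]2[C@H]2C(=O)c3c(OC)cc(OCc4ccccc4)cc3O[C@@H]2c2ccc(OC)cc2)cc1
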